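**Plan**

- Retrosynthesis: the acetates and the C3 silyl ether come off first. The lactone is then cut at C15–C16 and C16–O, leaving a C14 hydroxyl, a C15 vinyl iodide and CO. The feature that allows this is the five-membered ring O–C14–C1–C15–C16: the C14 oxygen and the sp2 carbon C15 are 1,3-related across C1, and C16 is a lone carbonyl carbon between them, with the exocyclic C15=C17 already in place.
- The 14-membered carbocycle is cut at C10–C11 (ring-closing metathesis, then diimide), C9–C10 (vinyl Grignard on a C8–C9 epoxide), C12–C13 (crotylstannane), C1–C15 (alkynylalane on a C14–C1 epoxide), C1=C14 (cross-metathesis) and C2–C3 (allylboration).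
- Forward order: the THF ring (C4–O–C7) is made first from (S)-linalool, then the chain grows C3 → C2/C1/C14/C13 → C15 → C12–C10, then the carbocycle closes, and the lactone ring closes last.
- Stereochemistry: C4 comes from (S)-linalool; C7/C8 and C14/C1 come from two Sharpless epoxidations (L-(+)-diethyl tartrate), each followed by an invertive opening; C3 comes from reagent-controlled allylboration; C12/C13 come from chelation-controlled crotylation.

Key step: step 23

Remark: cembrane numbering is used throughout (ring carbons C1–C14, acrylate carbons C15–C17). R* denotes the acetonide-protected THF unit (2S,5R)-2-methyl-5-[(4S)-2,2,4-trimethyl-1,3-dioxolan-4-yl]oxolan-2-yl (C4–C9). The mixtures at the ozonide carbon of 6, the acetal carbon of 18 and 33 and the C10=C11 geometry of 31 do not matter because these elements are removed later. Commercial (S)-(+)-linalool is assumed to be of high enantiomeric purity.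

**Route**

Step 1
Reactants: 1 (S)-(+)-linalool
Product: 2 (2E,6S)-2,6-dimethylocta-2,7-diene-1,6-diol
Conditions: SeO2 (cat.), t-BuOOH, salicylic acid (cat.), CH2Cl2, rt
Reagents that add atoms: tert-butyl hydroperoxide, CC(C)(C)OO
Why: SeO2-catalysed allylic oxidation (ene reaction, then [2,3]-sigmatropic shift) should hydroxylate the (E)-methyl group of the electron-rich trisubstituted alkene and leave the vinyl group and the carbinol centre untouched.

Step 2
Reactants: 2 (2E,6S)-2,6-dimethylocta-2,7-diene-1,6-diol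
Product: 4 (2S)-2-[(2R,5S)-5-ethenyl-5-methyloxolan-2-yl]propane-1,2-diol, via epoxy diol 3 (not isolated)
Conditions: Ti(OiPr)4 (cat.), L-(+)-diethyl tartrate (cat.), t-BuOOH, 4 Å molecular sieves, CH2Cl2, −20 °C; then camphorsulfonic acid (cat.), 0 °C → rt
Reagents that add atoms: tert-butyl hydroperoxide, CC(C)(C)OO
Why: Sharpless asymmetric epoxidation of the primary (E)-allylic alcohol should give the (7S,8S)-epoxide under reagent control, and 5-exo opening at C7 by the tertiary C4 hydroxyl with inversion then sets C7 (R), keeps C8 (S) and gives the 2,5-cis THF.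

Step 3
Reactants: 4 THF diol
Product: 5 (4S)-4-[(2R,5S)-5-ethenyl-5-methyloxolan-2-yl]-2,2,4-trimethyl-1,3-dioxolane
Conditions: Me2C(OMe)2, pyridinium p-toluenesulfonate (cat.), CH2Cl2, rt
Reagents that add atoms: 2,2-dimethoxypropane, COC(C)(C)OC
Why: acid-catalysed transacetalisation ties the tertiary/primary 1,2-diol into a dioxolane so that neither hydroxyl can form a bicyclic lactol with the C3 aldehyde made next.

Step 4
Reactants: 5 acetonide-protected vinyl THF
Product: 7 (2S,5R)-2-methyl-5-[(4S)-2,2,4-trimethyl-1,3-dioxolan-4-yl]oxolane-2-carbaldehyde, via ozonide 6 (not isolated)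
Conditions: O3, CH2Cl2, −78 °C; then PPh3, −78 °C → rt
Reagents that add atoms: ozone, [O-][O+]=O
Why: ozonolysis with reductive work-up cleaves the only alkene to the C3 aldehyde, which has a quaternary α-carbon and therefore cannot epimerise.

Step 5
Reactants: 7 THF aldehyde; 8 allylmagnesium bromide
Product: 10 (1R)-1-R*-but-3-en-1-ol, via borinate 9 (not isolated)
Conditions: (+)-Ipc2BOMe [from (−)-α-pinene], allylMgBr (8), Et2O, −78 °C → rt; then 7, −78 °C; then NaOH, H2O2, rt
Reagents that add atoms: allylmagnesium bromide (8), C=CC[Mg]Br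
Why: Brown allylboration through a chair Zimmerman–Traxler transition state is reagent-controlled, and the borane derived from (−)-α-pinene should attack the Re face of the aldehyde to set C3 (R).

Step 6
Reactants: 10 homoallylic alcohol
Product: 11 tert-butyldimethylsilyl ether of 10
Conditions: t-BuMe2SiOTf, 2,6-lutidine, CH2Cl2, −78 → 0 °C
Reagents that add atoms: tert-butyldimethylsilyl triflate, CC(C)(C)[Si](C)(C)OS(=O)(=O)C(F)(F)F
Why: the silyl triflate with a hindered base silylates the neopentyl-type C3 hydroxyl, and the TBS ether is chosen because it must outlast the mild acid of step 17 and the Lewis acid of step 24.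

Step 7
Reactants: 11 TBS ether; 12 methyl acrylate
Product: 13 methyl (2E,5R)-5-(tert-butyldimethylsilyloxy)-5-R*-pent-2-enoate
Conditions: methyl acrylate (12), second-generation Hoveyda–Grubbs catalyst (5 mol %), CH2Cl2, 40 °C
Reagents that add atoms: methyl acrylate (12), C=CC(=O)OC
Why: olefin cross-metathesis of a terminal alkene with an acrylate is reliably E-selective and selective for the cross product.

Step 8
Reactants: 13 enoate
Product: 14 (2E,5R)-5-(tert-butyldimethylsilyloxy)-5-R*-pent-2-en-1-ol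
Conditions: i-Bu2AlH, CH2Cl2, −78 °C
Reagents that add atoms: none
Why: 1,2-reduction of the enoate by the aluminium hydride gives the (E)-allylic alcohol without touching the acetonide or the silyl ether.

Step 9
Reactants: 14 allylic alcohol
Product: 15 [(2S,3S)-3-[(2R)-2-(tert-butyldimethylsilyloxy)-2-R*-ethyl]oxiran-2-yl]methanol
Conditions: Ti(OiPr)4 (cat.), L-(+)-diethyl tartrate (cat.), t-BuOOH, 4 Å molecular sieves, CH2Cl2, −20 °C
Reagents that add atoms: tert-butyl hydroperoxide, CC(C)(C)OO
Why: Sharpless asymmetric epoxidation of the (E)-allylic alcohol is reagent-controlled and should place the epoxide oxygen so that C14 has its final configuration and C1 the configuration to be inverted in step 10.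

Step 10
Reactants: 15 epoxy alcohol; 16 ethynyltrimethylsilane
Product: 17 (2R,3S)-3-[(2R)-2-(tert-butyldimethylsilyloxy)-2-R*-ethyl]-5-(trimethylsilyl)pent-4-yne-1,2-diol
Conditions: Me3SiC≡CH (16), n-BuLi, toluene, 0 °C; Et2AlCl; then 15, 0 °C → rt
Reagents that add atoms: ethynyltrimethylsilane (16), C#C[Si](C)(C)C
Why: alkynylalanes open 2,3-epoxy alcohols through the aluminium alkoxide at the carbon remote from the carbinol (C1) by SN2 attack, so C1 is set by inversion and ends up anti to the retained C14 hydroxyl.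

Step 11
Reactants: 17 alkynyl 1,2-diol
Product: 18 4-methoxybenzylidene acetal of 17
Conditions: 4-MeOC6H4CH(OMe)2, pyridinium p-toluenesulfonate (cat.), CH2Cl2, rt
Reagents that add atoms: 4-methoxybenzaldehyde dimethyl acetal, COc1ccc(cc1)C(OC)OC
Why: acid-catalysed acetal exchange converts the 1,2-diol into the dioxolane that serves as the precursor of a regiodefined PMB ether.

Step 12
Reactants: 18 anisylidene acetal
Product: 19 (2R,3S)-2-(4-methoxybenzyloxy)-3-[(2R)-2-(tert-butyldimethylsilyloxy)-2-R*-ethyl]-5-(trimethylsilyl)pent-4-yn-1-ol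
Conditions: i-Bu2AlH, CH2Cl2, −78 → 0 °C
Reagents that add atoms: none
Why: in the reductive acetal opening the aluminium binds the less hindered primary oxygen and hydride cleaves that C–O bond, which leaves the PMB group on the secondary C14 oxygen and frees the C13 hydroxyl.

Step 13
Reactants: 19 silylalkyne
Product: 20 (2R,3S)-2-(4-methoxybenzyloxy)-3-[(2R)-2-(tert-butyldimethylsilyloxy)-2-R*-ethyl]pent-4-yn-1-ol
Conditions: K2CO3, MeOH, rt
Reagents that add atoms: none
Why: carbonate-mediated methanolysis cleaves the alkynyl C–Si bond selectively and leaves the TBS ether, the acetonide and the PMB ether intact.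

Step 14
Reactants: 20 terminal alkyne
Product: 22 (2R,3R)-4-iodo-2-(4-methoxybenzyloxy)-3-[(2R)-2-(tert-butyldimethylsilyloxy)-2-R*-ethyl]pent-4-en-1-ol, via vinylalane 21 (not isolated)
Conditions: Ni(dppp)Cl2 (cat.), i-Bu2AlH, THF, rt; then N-iodosuccinimide, 0 °C
Reagents that add atoms: N-iodosuccinimide, O=C1CCC(=O)N1I
Why: nickel-catalysed hydroalumination of terminal alkynes with the dppp ligand places aluminium on the internal carbon, and iodinolysis of the C–Al bond then gives the 2-iodo-1-alkene (a net Markovnikov hydroiodination) at a stage where no other alkene is present.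

Step 15
Reactants: 22 iodoalkenyl alcohol
Product: 23 (2R,3R)-4-iodo-2-(4-methoxybenzyloxy)-3-[(2R)-2-(tert-butyldimethylsilyloxy)-2-R*-ethyl]pent-4-enal
Conditions: Dess–Martin periodinane, CH2Cl2, 0 °C → rt
Reagents that add atoms: none
Why: Dess–Martin oxidation under near-neutral conditions gives the α-alkoxy aldehyde without epimerising C14.

Step 16
Reactants: 23 α-PMB-oxy aldehyde; 24 (E)-crotyltributylstannane
Product: 25 (3S,4R,5R,6R)-7-iodo-5-(4-methoxybenzyloxy)-3-methyl-6-[(2R)-2-(tert-butyldimethylsilyloxy)-2-R*-ethyl]octa-1,7-dien-4-ol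
Conditions: (E)-crotyl-SnBu3 (24), MgBr2·OEt2, CH2Cl2, −25 °C
Reagents that add atoms: (E)-crotyltributylstannane (24), C/C=C/C[Sn](CCCC)(CCCC)CCCC
Why: in this chelation-controlled crotylstannane addition MgBr2 bridges the aldehyde and the C14 PMB ether, so attack anti to the C1 substituent should give the 13,14-syn relationship and the open antiperiplanar transition state the 12,13-syn relationship, which sets C13 (R) and C12 (S).

Step 17
Reactants: 25 crotyl adduct
Product: 26 triol with free C8 and C9 hydroxyls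
Conditions: AcOH/H2O (4:1), 40 °C
Reagents that add atoms: none
Why: mild acetal hydrolysis removes the acetonide, while the PMB ether, the hindered secondary TBS ether and the iodoalkene tolerate aqueous acetic acid.

Step 18
Reactants: 26 triol
Product: 28 C8–C9 epoxide, via tosylate 27 (not isolated)
Conditions: TsCl, Et3N, Bu2SnO (cat.), CH2Cl2, rt; then K2CO3, MeOH, rt
Reagents that add atoms: none
Why: tin-acetal-mediated sulfonylation selects the primary hydroxyl of the 1,2-diol over the isolated C13 hydroxyl, and intramolecular Williamson displacement by the tertiary alkoxide then closes the epoxide without touching the C8–O bond.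

Step 19
Reactants: 28 epoxide; 29 vinylmagnesium bromide
Product: 30 diene with C8 allyl carbinol and C12 vinyl group
Conditions: CH2=CHMgBr (29), CuI (cat.), THF, −40 → −20 °C
Reagents that add atoms: vinylmagnesium bromide (29), C=C[Mg]Br
Why: copper-catalysed Grignard opening of a 2,2-disubstituted epoxide occurs by SN2 attack at the CH2 terminus (C9) and forms C9–C10, and at this temperature the iodoalkene should be a spectator.

Step 20
Reactants: 30 diene
Product: 31 macrocyclic C10=C11 alkene (E/Z mixture)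
Conditions: second-generation Grubbs catalyst (10 mol %), CH2Cl2 (1 mM), 40 °C
Reagents that add atoms: none
Why: ring-closing metathesis joins the two monosubstituted alkenes into the 14-membered ring, while the 1,1-disubstituted iodoalkene is too hindered and electron-poor to enter the catalytic cycle.

Step 21
Reactants: 31 macrocyclic alkene
Product: 32 saturated macrocycle with C14 PMB ether and C15 vinyl iodide
Conditions: 2-nitrobenzenesulfonylhydrazide, Et3N, CH2Cl2, rt
Reagents that add atoms: none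
Why: diimide transfers H2 in a concerted syn fashion to the unhindered 1,2-disubstituted ring alkene, and because no metal hydride is involved the C–I bond and the deactivated iodoalkene should survive.

Step 22
Reactants: 32 saturated macrocycle
Product: 34 macrocyclic vinyl iodide with free C8/C13/C14 hydroxyls and C3 TBS ether, via anisylidene acetal 33 (not isolated)
Conditions: DDQ, 4 Å molecular sieves, CH2Cl2, 0 °C; then AcOH/H2O/THF, rt
Reagents that add atoms: none
Why: DDQ oxidation of the PMB ether gives an oxocarbenium ion that the neighbouring C13 hydroxyl traps as the cyclic acetal, which aqueous acetic acid then hydrolyses to the diol without cleaving the TBS ether.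

Step 23
Reactants: 34 vinyl iodide triol; 35 carbon monoxide
Product: 36 α-methylene-γ-lactone with free C8 and C13 hydroxyls and C3 TBS ether
Conditions: Pd(PPh3)4 (10 mol %), CO (1 atm), Et3N, MeCN, 60 °C
Reagents that add atoms: carbon monoxide (35), [C-]#[O+]
Why: Zerovalent palladium inserts into the C15–I bond, CO inserts to give the C16 acyl–palladium species, and the C14 hydroxyl attacks the acyl carbon, after which Et3N takes up HI and returns the catalyst. The closest known reaction type is the palladium-catalysed carbonylative lactonisation of hydroxy vinyl halides to α-methylene-γ-butyrolactones. The lactone ring (O–C14–C1–C15–C16) closes by 5-exo-trig attack of the C14 oxygen on the acyl carbon, which forms the C15–C16 and C16–O bonds. No stereocentre is created, and the ring fusion follows from C14 and C1 as fixed in steps 9 and 10. The step needs γ- over δ-lactonisation: the C14 oxygen is 1,3 to C15 and gives the five-membered ring, the C13 hydroxyl could only give a six-membered ring, the C3 oxygen is silylated, and the tertiary C8 hydroxyl is remote and hindered. Because the exocyclic methylene is already in the iodide, the Michael acceptor appears only here, after all basic and nucleophilic steps.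

Step 24
Reactants: 36 lactone diol
Product: 37 8,13-diacetate with C3 TBS ether
Conditions: Ac2O, Sc(OTf)3 (cat.), MeCN, −20 °C
Reagents that add atoms: acetic anhydride, CC(=O)OC(C)=O
Why: Lewis-acid-catalysed acylation with Sc(OTf)3 activates the anhydride enough to acetylate the tertiary C8 hydroxyl together with the secondary C13 hydroxyl, and the absence of a nucleophilic base spares the methylene lactone.

Step 25
Reactants: 37 diacetate
Product: 38 target compound (CID10479028)
Conditions: HF·pyridine, pyridine, THF, 0 °C → rt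
Reagents that add atoms: none
Why: fluoride-driven desilylation under buffered acidic conditions cleaves the hindered C3 TBS ether and leaves both acetates and the Michael acceptor intact.

**Compound list**

1 | (S)-(+)-linalool, (3S)-3,7-dimethylocta-1,6-dien-3-ol | C=C[C@@](C)(O)CCC=C(C)C | starting material
2 | (2E,6S)-2,6-dimethylocta-2,7-diene-1,6-diol | C=C[C@@](C)(O)CC/C=C(\C)CO | intermediate
3 | [(2S,3S)-3-[(3S)-3-hydroxy-3-methylpent-4-en-1-yl]-2-methyloxiran-2-yl]methanol | C=C[C@@](C)(O)CC[C@@H]1O[C@@]1(C)CO | intermediate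
4 | (2S)-2-[(2R,5S)-5-ethenyl-5-methyloxolan-2-yl]propane-1,2-diol (C4 S, C7 R, C8 S) | C=C[C@]1(C)CC[C@@H](O1)[C@@](C)(O)CO | intermediate
5 | (4S)-4-[(2R,5S)-5-ethenyl-5-methyloxolan-2-yl]-2,2,4-trimethyl-1,3-dioxolane | C=C[C@]1(C)CC[C@@H](O1)[C@]2(C)COC(C)(C)O2 | intermediate
6 | 3-R*-1,2,4-trioxolane (ozonide of 5, both epimers at the trioxolane carbon) | C1OC(OO1)[C@]2(C)CC[C@@H](O2)[C@]3(C)COC(C)(C)O3 | intermediate
7 | (2S,5R)-2-methyl-5-[(4S)-2,2,4-trimethyl-1,3-dioxolan-4-yl]oxolane-2-carbaldehyde | O=C[C@]1(C)CC[C@@H](O1)[C@]2(C)COC(C)(C)O2 | intermediate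
8 | allylmagnesium bromide | C=CC[Mg]Br | starting material
9 | O-bis(isopinocampheyl)boryl derivative of 10 | C=CC[C@@H](OB([C@H]1C[C@H]2C[C@H](C2(C)C)[C@@H]1C)[C@H]3C[C@H]4C[C@H](C4(C)C)[C@@H]3C)[C@]5(C)CC[C@@H](O5)[C@]6(C)COC(C)(C)O6 | intermediate
10 | (1R)-1-R*-but-3-en-1-ol (C3 R) | C=CC[C@@H](O)[C@]1(C)CC[C@@H](O1)[C@]2(C)COC(C)(C)O2 | intermediate
11 | tert-butyldimethylsilyl ether of 10 | C=CC[C@@H](O[Si](C)(C)C(C)(C)C)[C@]1(C)CC[C@@H](O1)[C@]2(C)COC(C)(C)O2 | intermediate
12 | methyl acrylate | C=CC(=O)OC | starting material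
13 | methyl (2E,5R)-5-(tert-butyldimethylsilyloxy)-5-R*-pent-2-enoate | COC(=O)/C=C/C[C@@H](O[Si](C)(C)C(C)(C)C)[C@]1(C)CC[C@@H](O1)[C@]2(C)COC(C)(C)O2 | intermediate
14 | (2E,5R)-5-(tert-butyldimethylsilyloxy)-5-R*-pent-2-en-1-ol | OC/C=C/C[C@@H](O[Si](C)(C)C(C)(C)C)[C@]1(C)CC[C@@H](O1)[C@]2(C)COC(C)(C)O2 | intermediate
15 | [(2S,3S)-3-[(2R)-2-(tert-butyldimethylsilyloxy)-2-R*-ethyl]oxiran-2-yl]methanol (C14–C1 epoxide) | OC[C@@H]1O[C@H]1C[C@@H](O[Si](C)(C)C(C)(C)C)[C@]2(C)CC[C@@H](O2)[C@]3(C)COC(C)(C)O3 | intermediate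
16 | ethynyltrimethylsilane | C#C[Si](C)(C)C | starting material
17 | (2R,3S)-3-[(2R)-2-(tert-butyldimethylsilyloxy)-2-R*-ethyl]-5-(trimethylsilyl)pent-4-yne-1,2-diol (C14 R, C1 S) | OC[C@H](O)[C@H](C#C[Si](C)(C)C)C[C@@H](O[Si](C)(C)C(C)(C)C)[C@]1(C)CC[C@@H](O1)[C@]2(C)COC(C)(C)O2 | intermediate
18 | 13,14-O-(4-methoxybenzylidene) acetal of 17 (both epimers at the acetal carbon) | COc1ccc(cc1)C2OC[C@H](O2)[C@H](C#C[Si](C)(C)C)C[C@@H](O[Si](C)(C)C(C)(C)C)[C@]3(C)CC[C@@H](O3)[C@]4(C)COC(C)(C)O4 | intermediate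
19 | (2R,3S)-2-(4-methoxybenzyloxy)-3-[(2R)-2-(tert-butyldimethylsilyloxy)-2-R*-ethyl]-5-(trimethylsilyl)pent-4-yn-1-ol | OC[C@H](OCc1ccc(OC)cc1)[C@H](C#C[Si](C)(C)C)C[C@@H](O[Si](C)(C)C(C)(C)C)[C@]2(C)CC[C@@H](O2)[C@]3(C)COC(C)(C)O3 | intermediate
20 | (2R,3S)-2-(4-methoxybenzyloxy)-3-[(2R)-2-(tert-butyldimethylsilyloxy)-2-R*-ethyl]pent-4-yn-1-ol | OC[C@H](OCc1ccc(OC)cc1)[C@H](C#C)C[C@@H](O[Si](C)(C)C(C)(C)C)[C@]2(C)CC[C@@H](O2)[C@]3(C)COC(C)(C)O3 | intermediate
21 | α-vinylalane of 20 (diisobutylaluminium on C15 and on the C13 oxygen) | CC(C)C[Al](CC(C)C)OC[C@H](OCc1ccc(OC)cc1)[C@H](C(=C)[Al](CC(C)C)CC(C)C)C[C@@H](O[Si](C)(C)C(C)(C)C)[C@]2(C)CC[C@@H](O2)[C@]3(C)COC(C)(C)O3 | intermediate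
22 | (2R,3R)-4-iodo-2-(4-methoxybenzyloxy)-3-[(2R)-2-(tert-butyldimethylsilyloxy)-2-R*-ethyl]pent-4-en-1-ol (C1 unchanged in space; its CIP label is R while C15 carries iodine) | OC[C@H](OCc1ccc(OC)cc1)[C@H](C(I)=C)C[C@@H](O[Si](C)(C)C(C)(C)C)[C@]2(C)CC[C@@H](O2)[C@]3(C)COC(C)(C)O3 | intermediate
23 | (2R,3R)-4-iodo-2-(4-methoxybenzyloxy)-3-[(2R)-2-(tert-butyldimethylsilyloxy)-2-R*-ethyl]pent-4-enal | O=C[C@H](OCc1ccc(OC)cc1)[C@H](C(I)=C)C[C@@H](O[Si](C)(C)C(C)(C)C)[C@]2(C)CC[C@@H](O2)[C@]3(C)COC(C)(C)O3 | intermediate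
24 | (E)-crotyltributylstannane | C/C=C/C[Sn](CCCC)(CCCC)CCCC | starting material
25 | (3S,4R,5R,6R)-7-iodo-5-(4-methoxybenzyloxy)-3-methyl-6-[(2R)-2-(tert-butyldimethylsilyloxy)-2-R*-ethyl]octa-1,7-dien-4-ol (C12 S, C13 R, C14 R) | C=C[C@H](C)[C@@H](O)[C@H](OCc1ccc(OC)cc1)[C@H](C(I)=C)C[C@@H](O[Si](C)(C)C(C)(C)C)[C@]2(C)CC[C@@H](O2)[C@]3(C)COC(C)(C)O3 | intermediate
26 | triol from 25 by loss of the acetonide (free C8, C9 and C13 hydroxyls, C8 S) | C=C[C@H](C)[C@@H](O)[C@H](OCc1ccc(OC)cc1)[C@H](C(I)=C)C[C@@H](O[Si](C)(C)C(C)(C)C)[C@]2(C)CC[C@@H](O2)[C@@](C)(O)CO | intermediate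
27 | C9 4-methylbenzenesulfonate of 26 | C=C[C@H](C)[C@@H](O)[C@H](OCc1ccc(OC)cc1)[C@H](C(I)=C)C[C@@H](O[Si](C)(C)C(C)(C)C)[C@]2(C)CC[C@@H](O2)[C@@](C)(O)COS(=O)(=O)c3ccc(C)cc3 | intermediate
28 | (8S)-C8–C9 epoxide (2-methyloxiran-2-yl on C7) | C=C[C@H](C)[C@@H](O)[C@H](OCc1ccc(OC)cc1)[C@H](C(I)=C)C[C@@H](O[Si](C)(C)C(C)(C)C)[C@]2(C)CC[C@@H](O2)[C@]3(C)CO3 | intermediate
29 | vinylmagnesium bromide | C=C[Mg]Br | starting material
30 | acyclic diene: C8 tertiary carbinol with allyl group (C9–C10=CH2), C12 vinyl, C13 OH, C14 OPMB, C15 iodoalkene, C3 OTBS | C=C[C@H](C)[C@@H](O)[C@H](OCc1ccc(OC)cc1)[C@H](C(I)=C)C[C@@H](O[Si](C)(C)C(C)(C)C)[C@]2(C)CC[C@@H](O2)[C@@](C)(O)CC=C | intermediate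
31 | 14-membered carbocycle with C10=C11 alkene (E/Z), 4,7-oxygen bridge, C1 1-iodovinyl, C3 OTBS, C8 OH, C13 OH, C14 OPMB (3R,4S,7R,8S,12S,13R,14R; C1 as in the target) | COc1ccc(CO[C@H]2[C@H](O)[C@@H](C)C=CC[C@](C)(O)[C@H]3CC[C@](C)(O3)[C@H](O[Si](C)(C)C(C)(C)C)C[C@H]2C(I)=C)cc1 | intermediate
32 | 10,11-dihydro derivative of 31 | COc1ccc(CO[C@H]2[C@H](O)[C@@H](C)CCC[C@](C)(O)[C@H]3CC[C@](C)(O3)[C@H](O[Si](C)(C)C(C)(C)C)C[C@H]2C(I)=C)cc1 | intermediate
33 | 13,14-O-(4-methoxybenzylidene) acetal of 34 (both epimers at the acetal carbon) | COc1ccc(cc1)C4O[C@H]2[C@H](O4)[C@@H](C)CCC[C@](C)(O)[C@H]3CC[C@](C)(O3)[C@H](O[Si](C)(C)C(C)(C)C)C[C@H]2C(I)=C | intermediate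
34 | macrocyclic C15 vinyl iodide with free C8, C13 and C14 hydroxyls and C3 OTBS | O[C@H]1[C@H](O)[C@@H](C)CCC[C@](C)(O)[C@H]2CC[C@](C)(O2)[C@H](O[Si](C)(C)C(C)(C)C)C[C@H]1C(I)=C | intermediate
35 | carbon monoxide | [C-]#[O+] | starting material
36 | α-methylene-γ-lactone (1S,3R,4S,7R,8S,12S,13R,14R) with free C8 and C13 hydroxyls and C3 OTBS | C=C1C(=O)O[C@H]2[C@H](O)[C@@H](C)CCC[C@](C)(O)[C@H]3CC[C@](C)(O3)[C@H](O[Si](C)(C)C(C)(C)C)C[C@@H]12 | intermediate
37 | 8,13-diacetate of 36 | C=C1C(=O)O[C@H]2[C@H](OC(C)=O)[C@@H](C)CCC[C@](C)(OC(C)=O)[C@H]3CC[C@](C)(O3)[C@H](O[Si](C)(C)C(C)(C)C)C[C@@H]12 | intermediate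
38 | CID10479028, the 3-hydroxy 8,13-diacetate | C=C1C(=O)O[C@H]2[C@H](OC(C)=O)[C@@H](C)CCC[C@](C)(OC(C)=O)[C@H]3CC[C@](C)(O3)[C@H](O)C[C@@H]12 | target

**Totals and risks**

Total step count: 25. Longest linear sequence: 25 steps (1 → 38); the route is linear.

Steps most likely to fail, each with one fallback:

1. Step 14. The regiochemistry of the hydroalumination may drift towards the terminal carbon, or the alkyne may be deprotonated instead of hydrometallated, under the influence of the aluminium alkoxide and the neighbouring PMB ether. Fallback: from 20, ruthenium-catalysed Markovnikov hydrosilylation (Et3SiH, [Cp*Ru(MeCN)3]PF6 cat., CH2Cl2, 0 °C), which tolerates the free hydroxyl, would give the 2-(triethylsilyl)alkene F1. Iododesilylation (N-iodosuccinimide, hexafluoroisopropanol, 0 °C) then returns to 22.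

2. Step 20. Intermolecular metathesis may outrun closure of the 14-membered ring, or the homoallylic hydroxyls may hold back the catalyst. Fallback: from 30, DDQ under anhydrous conditions would convert the C13 hydroxyl and the C14 PMB ether into the cyclic anisylidene acetal F2. This removes the free secondary hydroxyl and fixes C12–C1 in a dioxolane turn, so the closure is run on a templated substrate. Ring-closing metathesis of F2 would give the macrocyclic alkene F3, diimide reduction gives 33, and the hydrolysis of step 22 returns to 34.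

3. Step 24. The Lewis acid may cause loss or silyl-to-acetyl exchange of the C3 ether, or ionisation and elimination at the tertiary C8 carbinol. Fallback: acetylate under basic conditions before the Michael acceptor exists. From 32, Ac2O/DMAP/Et3N (CH2Cl2, 40 °C) would give the 8,13-diacetate F4. DDQ in wet CH2Cl2 then removes the PMB group, with no free neighbouring hydroxyl to intercept the oxocarbenium ion, and gives the 14-hydroxy diacetate F5. The carbonylation of step 23 applied to F5 returns to the route at 37.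

**Further compounds**

F1 | step 14 | (2R,3R)-2-(4-methoxybenzyloxy)-3-[(2R)-2-(tert-butyldimethylsilyloxy)-2-R*-ethyl]-4-(triethylsilyl)pent-4-en-1-ol | OC[C@H](OCc1ccc(OC)cc1)[C@H](C(=C)[Si](CC)(CC)CC)C[C@@H](O[Si](C)(C)C(C)(C)C)[C@]2(C)CC[C@@H](O2)[C@]3(C)COC(C)(C)O3
F2 | step 20 | 13,14-O-(4-methoxybenzylidene) acetal of diene 30 | C=C[C@H](C)[C@H]4OC(c5ccc(OC)cc5)O[C@@H]4[C@H](C(I)=C)C[C@@H](O[Si](C)(C)C(C)(C)C)[C@]2(C)CC[C@@H](O2)[C@@](C)(O)CC=C
F3 | step 20 | 10,11-didehydro derivative of acetal 33 (E/Z) | COc1ccc(cc1)C4O[C@H]2[C@H](O4)[C@@H](C)C=CC[C@](C)(O)[C@H]3CC[C@](C)(O3)[C@H](O[Si](C)(C)C(C)(C)C)C[C@H]2C(I)=C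
F4 | step 24 | 8,13-diacetate of 32 | COc1ccc(CO[C@H]2[C@H](OC(C)=O)[C@@H](C)CCC[C@](C)(OC(C)=O)[C@H]3CC[C@](C)(O3)[C@H](O[Si](C)(C)C(C)(C)C)C[C@H]2C(I)=C)cc1
F5 | step 24 | 14-hydroxy 8,13-diacetate vinyl iodide | O[C@H]1[C@H](OC(C)=O)[C@@H](C)CCC[C@](C)(OC(C)=O)[C@H]2CC[C@](C)(O2)[C@H](O[Si](C)(C)C(C)(C)C)C[C@H]1C(I)=C
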